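(The readings were generated by integration with made-up constants.)

Where does the target stand after 30 h as the charge of starting material climbs, with reagent and initiator held, and does the row peak?

| flask | starting material | reagent | initiator | remark | time |
|---|---|---|---|---|---|
| cedar | 0.020 M | 1.1 M | 16 mM | run made earlier |  |
| larch | 0.020 M | 1.68 M | 8 mM | run made earlier |  |
| Thursday's | 0.020 M | 1.68 M | 16 mM |  | 30 h |
| Tuesday's | 0.060 M | 1.68 M | 16 mM |  | 30 h |
| Wednesday's | 0.20 M | 1.68 M | 16 mM |  | 30 h |
| Friday's | 0.50 M | 1.68 M | 16 mM |  | 30 h |
| Saturday's | 1.5 M | 1.68 M | 16 mM |  | 30 h |

| run | time / h | target / % | starting material / % |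
|---|---|---|---|
| cedar | 1.33 | 4 | 94 |
| cedar | 4.00 | 17 | 82 |
| cedar | 6.00 | 20 | 69 |
| cedar | 10.0 | 39 | 56 |
| cedar | 15.0 | 49 | 36 |
| cedar | 20.0 | 65 | 27 |
| larch | 1.33 | 2 | 99 |
| larch | 2.50 | 5 | 91 |
| larch | 4.00 | 10 | 89 |
| larch | 6.00 | 14 | 84 |
| larch | 10.0 | 23 | 72 |
| larch | 20.0 | 37 | 52 |

(scatter of a reading: 1.5 percentage points)

- a species is counted by the starting material in it: one side product counts as two
- the numbers in the tables scatter by 1.5 percentage points (one standard deviation)
- what may be going on: initiator -> 2 initiating radical; starting material + initiating radical -> capped initiator + first chain carrier; reagent + first chain carrier -> target + second chain carrier; starting material + second chain carrier -> released group + first chain carrier; first chain carrier -> ended carrier; 2 second chain carrier -> ended chains; starting material + target -> side product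
- "hardly changes" means that all values lie within two and a half points (for a concentration: within two and a half percent of the largest)

* [target] at the end for Thursday's, Tuesday's, Wednesday's, Friday's, Saturday's, in this order
* how the row runs (falls all the way / rises, then falls / rises all the way / hardly changes / falls, then rises)

Two readings of the earlier runs quarrel over this. The supply view says a flask turns over a fixed amount per hour, whatever its charge. Larch lost 0.480 mM h⁻¹ of starting material over its 20.0 h. Cedar lost 0.730 mM h⁻¹, with 16 mM of initiator against larch's 8 mM, but with less reagent. Scaling larch in proportion to 16 mM of initiator gives a supply S = 0.960 mM h⁻¹. The ceiling is then C = 0.0288 M, supply times run time, the most target a flask makes in the run if S holds.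

The fraction view says a fixed share of the starting material goes each hour. Larch scaled the same way gives κ = 0.0654 h⁻¹, the first-order rate constant of that loss, so in this view 85.9% of any charge turns over in the run. Counted as target, that is 0.172 M for Wednesday's flask, and in this view the row climbs with the charge.

I commit to the ceiling. Thursday's charge is less than C, so starting material is the limiting reagent there. Tuesday's charge is more than C, so its target should stand near C. Beyond that, starting material + target → side product can pull the row down from C, which gives a peak.

The forecast, made from the supply side, reads 0.016 M, 0.031 M, 0.023 M, 0.012 M, 0.0043 M, rises, then falls, since at high charge “target is destroyed by starting material”.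

The flask gives 0.0171 M, 0.0278 M, 0.0465 M, 0.0434 M, 0.0158 M: rises, then falls.

    initiator → 2 initiating radical (k = 0.0210 h⁻¹)
    starting material + initiating radical → capped initiator + first chain carrier (k = 1.80 × 10⁷ M⁻¹ h⁻¹)
    reagent + first chain carrier → target + second chain carrier (k = 1.00 × 10⁵ M⁻¹ h⁻¹)
    starting material + second chain carrier → released group + first chain carrier (k = 1.10 × 10⁵ M⁻¹ h⁻¹)
    first chain carrier → ended carrier (k = 20000 h⁻¹)
    2 second chain carrier → ended chains (k = 2.50 × 10⁶ M⁻¹ s⁻¹)
    starting material + target → side product (k = 0.150 M⁻¹ h⁻¹)

The fraction view's target figure holds for Thursday's flask, where its 0.0172 M stands beside 0.0171 M, but for Tuesday's flask its 0.0516 M lies far above 0.0278 M. In Thursday's flask the target's half-life against side product alone, taken at the concentrations as charged, is 9.6 d, longer than the run. Side product counts two, so half its amount is target eaten. Tuesday's flask therefore made 0.0303 M of target against C = 0.0288 M. Friday's flask made 0.0998 M, which is 3.47 times C.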